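With the rings lettered A to E from the 2,4,6-trihydroxyphenoxy end, rings A, C and E are benzenes oxygenated at C1, C2, C3 and C5, so each is an isomer of a 4-oxy-6-(oxymethyl)-2H-pyran-2-one. The route rests on disconnecting, in each of these rings, the C–C bond beside the oxygen-bearing carbon that lies between two hydroxyls. The precursor is a tris-pyranone in which the intact trimethoxylated rings B and D are held by simple CH2–O and pyranone C4–O bonds. In one operation methoxide opens the three lactones and Claisen closure of the exocyclic carbon C7 onto the lactone carbon C2 creates rings A, C and E, with all four diaryl ether bonds already in place.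

Key step: step 12

Remark: the target has no stereocentres; each Baeyer–Villiger oxidation is run through to the phenol without isolating the aryl formate and counts as one step; pyranone positions are numbered O1, C2 (carbonyl) to C6, with C7 the exocyclic carbon on C6.

Step 1
Reactants: 1 3,4,5-trimethoxyphenol
Product: 2 6-hydroxy-2,3,4-trimethoxybenzaldehyde
Conditions: MgCl2, Et3N, (CH2O)n, MeCN, reflux; then 1 M HCl
Reagents that add atoms: paraformaldehyde (as formaldehyde), C=O
Why: Magnesium-mediated ortho-formylation (Casnati–Skattebøl reaction): the magnesium phenoxide delivers formaldehyde only ortho to the hydroxyl, the two ortho positions of 1 are equivalent, and a second formaldehyde oxidises the benzylic alkoxide to the aldehyde, so a single salicylaldehyde should result.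

Step 2
Reactants: 3 4-methoxy-6-methyl-2H-pyran-2-one
Product: 4 6-(bromomethyl)-4-methoxy-2H-pyran-2-one
Conditions: NBS, (PhCO2)2 (cat.), PhCF3, reflux
Reagents that add atoms: N-bromosuccinimide, O=C1CCC(=O)N1Br
Why: Wohl–Ziegler radical bromination: hydrogen abstraction is favoured at the 6-methyl group because the radical is delocalised through the pyranone diene, while the low bromine concentration under radical conditions suppresses ionic bromination at C3.

Step 3
Reactants: 2 6-hydroxy-2,3,4-trimethoxybenzaldehyde; 4 6-(bromomethyl)-4-methoxy-2H-pyran-2-one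
Product: 5 2,3,4-trimethoxy-6-[(4-methoxy-2-oxo-2H-pyran-6-yl)methoxy]benzaldehyde
Conditions: K2CO3, DMF, rt
Reagents that add atoms: none
Why: Williamson ether synthesis: the acidic, formyl-conjugated phenol is deprotonated by carbonate and displaces the primary allylic-type bromide by SN2, the 4-methoxy enol ether being a much poorer electrophile and the temperature too low for aldol closure of the aryloxymethyl group onto the aldehyde.

Step 4
Reactants: 5 2,3,4-trimethoxy-6-[(4-methoxy-2-oxo-2H-pyran-6-yl)methoxy]benzaldehyde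
Product: 7 6-[(2-hydroxy-3,4,5-trimethoxyphenoxy)methyl]-4-methoxy-2H-pyran-2-one, via aryl formate 6 (not isolated)
Conditions: mCPBA, CH2Cl2, 0 °C to rt; then MeOH, HCl (cat.), rt
Reagents that add atoms: 3-chloroperoxybenzoic acid, OOC(=O)c1cccc(Cl)c1
Why: Baeyer–Villiger oxidation (Dakin-type): the electron-rich aryl group flanked by two oxygen substituents migrates in preference to hydrogen, the electron-poor pyranone is inert to the peracid, and the aryl formate is far more labile towards acid-catalysed transesterification than the lactone or the CH2–O ether.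

Step 5
Reactants: 8 4-hydroxy-6-methyl-2H-pyran-2-one (triacetic acid lactone)
Product: 9 4-bromo-6-methyl-2H-pyran-2-one
Conditions: PBr3, DMF, 0 °C to 60 °C
Reagents that add atoms: phosphorus tribromide, BrP(Br)Br
Why: Vilsmeier-type deoxybromination of a vinylogous acid: the 4-hydroxyl is activated as an iminium ether and bromide then substitutes at C4 by addition–elimination, a standard conversion of 4-hydroxypyranones into 4-bromopyranones.

Step 6
Reactants: 9 4-bromo-6-methyl-2H-pyran-2-one
Product: 10 4-bromo-6-(bromomethyl)-2H-pyran-2-one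
Conditions: NBS, AIBN (cat.), PhCF3, reflux
Reagents that add atoms: N-bromosuccinimide, O=C1CCC(=O)N1Br
Why: Wohl–Ziegler radical bromination of the 6-methyl group as in step 2; the vinylic C4–Br takes no part in the radical chain.

Step 7
Reactants: 2 6-hydroxy-2,3,4-trimethoxybenzaldehyde; 10 4-bromo-6-(bromomethyl)-2H-pyran-2-one
Product: 11 6-[(4-bromo-2-oxo-2H-pyran-6-yl)methoxy]-2,3,4-trimethoxybenzaldehyde
Conditions: K2CO3, acetone, 0 °C, 10 in excess (2 equiv), slow addition of 2
Reagents that add atoms: none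
Why: Williamson ether synthesis: SN2 at the primary allylic-type bromide should outrun addition–elimination at the vinylic C4–Br for the weakly nucleophilic, formyl-conjugated phenoxide, and low temperature, a weak base and an excess of 10 hold the reaction at mono-substitution.

Step 8
Reactants: 7 6-[(2-hydroxy-3,4,5-trimethoxyphenoxy)methyl]-4-methoxy-2H-pyran-2-one; 11 6-[(4-bromo-2-oxo-2H-pyran-6-yl)methoxy]-2,3,4-trimethoxybenzaldehyde
Product: 12 2,3,4-trimethoxy-6-[(4-{2,3,4-trimethoxy-6-[(4-methoxy-2-oxo-2H-pyran-6-yl)methoxy]phenoxy}-2-oxo-2H-pyran-6-yl)methoxy]benzaldehyde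
Conditions: K2CO3, DMF, 0 °C to rt, Ar
Reagents that add atoms: none
Why: Addition–elimination (vinylogous acyl substitution) at C4 of a 4-bromopyranone, a known way to 4-aryloxypyranones: C4 is unhindered and activated by the lactone carbonyl, so the di-ortho-substituted phenoxide of 7 should add and expel bromide, while carbonate at room temperature does not enolise the aryloxymethyl groups next to the aldehyde.

Step 9
Reactants: 12 2,3,4-trimethoxy-6-[(4-{2,3,4-trimethoxy-6-[(4-methoxy-2-oxo-2H-pyran-6-yl)methoxy]phenoxy}-2-oxo-2H-pyran-6-yl)methoxy]benzaldehyde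
Product: 14 6-[(2-hydroxy-3,4,5-trimethoxyphenoxy)methyl]-4-{2,3,4-trimethoxy-6-[(4-methoxy-2-oxo-2H-pyran-6-yl)methoxy]phenoxy}-2H-pyran-2-one, via aryl formate 13 (not isolated)
Conditions: mCPBA, CH2Cl2, 0 °C to rt; then MeOH, HCl (cat.), 0 °C
Reagents that add atoms: 3-chloroperoxybenzoic acid, OOC(=O)c1cccc(Cl)c1
Why: Baeyer–Villiger oxidation as in step 4: the push–pull double bonds of both pyranones are too electron-poor for epoxidation, and the short, cold acidic methanolysis removes only the formate and leaves the 4-aryloxy enol ether untouched.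

Step 10
Reactants: 10 4-bromo-6-(bromomethyl)-2H-pyran-2-one
Product: 15 4-bromo-6-(methoxymethyl)-2H-pyran-2-one
Conditions: AgOSO2CF3, 2,6-di-tert-butylpyridine, MeOH–CH2Cl2, rt, dark
Reagents that add atoms: methanol, CO
Why: Silver-assisted solvolysis: the silver cation pulls only the sp3 bromide away as AgBr while methanol attacks the methylene carbon, and the hindered pyridine keeps the medium neutral and free of methoxide, so the vinylic C4–Br survives.

Step 11
Reactants: 14 6-[(2-hydroxy-3,4,5-trimethoxyphenoxy)methyl]-4-{2,3,4-trimethoxy-6-[(4-methoxy-2-oxo-2H-pyran-6-yl)methoxy]phenoxy}-2H-pyran-2-one; 15 4-bromo-6-(methoxymethyl)-2H-pyran-2-one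
Product: 16 4-{2,3,4-trimethoxy-6-[(4-methoxy-2-oxo-2H-pyran-6-yl)methoxy]phenoxy}-6-({3,4,5-trimethoxy-2-{[6-(methoxymethyl)-2-oxo-2H-pyran-4-yl]oxy}phenoxy}methyl)-2H-pyran-2-one (tris-pyranone)
Conditions: K2CO3, DMF, rt, Ar
Reagents that add atoms: none
Why: Addition–elimination at C4 of the 4-bromopyranone as in step 8; the phenoxide of 14 is the only strong nucleophile present and the methoxymethyl group of 15 is inert.

Step 12
Reactants: 16 tris-pyranone
Product: 18 octa-O-methyl pentamer 2-{2-[3,5-dihydroxy-4-(2-(3,5-dihydroxy-4-methoxyphenoxy)-3,4,5-trimethoxyphenoxy)phenoxy]-3,4,5-trimethoxyphenoxy}-5-methoxybenzene-1,3-diol, via ring-opened triester 17 (not isolated)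
Conditions: Mg(OMe)2 (excess), MeOH–THF, 0 °C to reflux, Ar, dilute; then cold 1 M HCl
Reagents that add atoms: none
Why: Proposed new method: in each pyranone methoxide should add to the lactone carbonyl C2 and open the ring to the C6 enolate, giving a methyl (2E)-3,6-dioxy-5-oxohex-2-enoate unit whose ester and ketone arm are cis across the enol-ether double bond because they came from one ring; the ketone enolate at the oxygen-bearing former C7 then attacks the ester, expels methoxide, and the resulting cyclohexenedione tautomerises irreversibly to a resorcinolate. The closest known reaction type is the alkoxide-mediated conversion of 4-alkoxy-6-methylpyran-2-ones, through their ring-opened 3-alkoxy-5-oxohexenoates, into 5-alkoxyresorcinols, together with the Mg(OMe)2 pyranone-to-arene conversions of biomimetic polyketide chemistry; three rings at once and aryloxy groups at C4 and C7 have no precedent. Rings A, C and E are each closed by a 6-(enolendo)-exo-trig Claisen (Dieckmann-type) condensation that forms the C7–C2 bond. No stereocentre is created. The step needs attack at C2 and not addition–elimination at C4, which would expel the ring B or ring D aryloxide and cut the chain: the magnesium-bound lactone carbonyl is the hardest electrophile, the C4 positions of the two aryloxy-pyranones are screened by di-ortho-substituted aryl groups, and the opened units rest as dienolates that resist conjugate addition. Opening, relactonisation and enolate equilibration are reversible while aromatisation is not, so each unit should funnel on its own to its benzene ring.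

Step 13
Reactants: 18 octa-O-methyl pentamer
Product: 19 2-{2-[4-(2-(3,4,5-trihydroxyphenoxy)-3,4,5-trihydroxyphenoxy)-3,5-dihydroxyphenoxy]-3,4,5-trihydroxyphenoxy}benzene-1,3,5-triol (CNP0273977.0)
Conditions: BBr3 (excess), CH2Cl2, −78 °C to rt, Ar; then degassed ice-water
Reagents that add atoms: none
Why: Lewis acid-mediated ether cleavage: BBr3 coordinates each methoxy oxygen and bromide removes the methyl group by SN2, whereas the diaryl ether bonds offer no sp3 carbon to attack and the free phenols are only borylated until hydrolysis.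

Compound list
1 | 3,4,5-trimethoxyphenol | COc1cc(O)cc(OC)c1OC | starting material
2 | 6-hydroxy-2,3,4-trimethoxybenzaldehyde | O=Cc1c(O)cc(OC)c(OC)c1OC | intermediate
3 | 4-methoxy-6-methyl-2H-pyran-2-one | COC1=CC(=O)OC(C)=C1 | starting material
4 | 6-(bromomethyl)-4-methoxy-2H-pyran-2-one | COC1=CC(=O)OC(CBr)=C1 | intermediate
5 | 2,3,4-trimethoxy-6-[(4-methoxy-2-oxo-2H-pyran-6-yl)methoxy]benzaldehyde | COC1=CC(=O)OC(COc2cc(OC)c(OC)c(OC)c2C=O)=C1 | intermediate
6 | 2,3,4-trimethoxy-6-[(4-methoxy-2-oxo-2H-pyran-6-yl)methoxy]phenyl formate | COC1=CC(=O)OC(COc2cc(OC)c(OC)c(OC)c2OC=O)=C1 | intermediate (not isolated)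
7 | 6-[(2-hydroxy-3,4,5-trimethoxyphenoxy)methyl]-4-methoxy-2H-pyran-2-one | COC1=CC(=O)OC(COc2cc(OC)c(OC)c(OC)c2O)=C1 | intermediate
8 | 4-hydroxy-6-methyl-2H-pyran-2-one (triacetic acid lactone) | CC1=CC(O)=CC(=O)O1 | starting material
9 | 4-bromo-6-methyl-2H-pyran-2-one | CC1=CC(Br)=CC(=O)O1 | intermediate
10 | 4-bromo-6-(bromomethyl)-2H-pyran-2-one | BrCC1=CC(Br)=CC(=O)O1 | intermediate
11 | 6-[(4-bromo-2-oxo-2H-pyran-6-yl)methoxy]-2,3,4-trimethoxybenzaldehyde | BrC1=CC(=O)OC(COc2cc(OC)c(OC)c(OC)c2C=O)=C1 | intermediate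
12 | 2,3,4-trimethoxy-6-[(4-{2,3,4-trimethoxy-6-[(4-methoxy-2-oxo-2H-pyran-6-yl)methoxy]phenoxy}-2-oxo-2H-pyran-6-yl)methoxy]benzaldehyde | COC1=CC(=O)OC(COc2cc(OC)c(OC)c(OC)c2OC2=CC(=O)OC(COc3cc(OC)c(OC)c(OC)c3C=O)=C2)=C1 | intermediate
13 | formate ester of 14 (aryl formate from Baeyer–Villiger oxidation of 12) | COC1=CC(=O)OC(COc2cc(OC)c(OC)c(OC)c2OC2=CC(=O)OC(COc3cc(OC)c(OC)c(OC)c3OC=O)=C2)=C1 | intermediate (not isolated)
14 | 6-[(2-hydroxy-3,4,5-trimethoxyphenoxy)methyl]-4-{2,3,4-trimethoxy-6-[(4-methoxy-2-oxo-2H-pyran-6-yl)methoxy]phenoxy}-2H-pyran-2-one | COC1=CC(=O)OC(COc2cc(OC)c(OC)c(OC)c2OC2=CC(=O)OC(COc3cc(OC)c(OC)c(OC)c3O)=C2)=C1 | intermediate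
15 | 4-bromo-6-(methoxymethyl)-2H-pyran-2-one | COCC1=CC(Br)=CC(=O)O1 | intermediate
16 | tris-pyranone: 4-{2,3,4-trimethoxy-6-[(4-methoxy-2-oxo-2H-pyran-6-yl)methoxy]phenoxy}-6-({3,4,5-trimethoxy-2-{[6-(methoxymethyl)-2-oxo-2H-pyran-4-yl]oxy}phenoxy}methyl)-2H-pyran-2-one | COC1=CC(=O)OC(COc2cc(OC)c(OC)c(OC)c2OC2=CC(=O)OC(COc3cc(OC)c(OC)c(OC)c3OC3=CC(=O)OC(COC)=C3)=C2)=C1 | intermediate
17 | ring-opened triester: each pyranone of 16 as a methyl (2E)-3-oxy-5-oxo-6-oxyhex-2-enoate unit, ester cis to the C4 methylene | COC(=O)/C=C(/OC)CC(=O)COc1cc(OC)c(OC)c(OC)c1O/C(=C/C(=O)OC)CC(=O)COc1cc(OC)c(OC)c(OC)c1O/C(=C/C(=O)OC)CC(=O)COC | intermediate (not isolated)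
18 | octa-O-methyl pentamer with six free hydroxyls: 2-{2-[3,5-dihydroxy-4-(2-(3,5-dihydroxy-4-methoxyphenoxy)-3,4,5-trimethoxyphenoxy)phenoxy]-3,4,5-trimethoxyphenoxy}-5-methoxybenzene-1,3-diol | COc1cc(O)c(Oc2cc(OC)c(OC)c(OC)c2Oc2cc(O)c(Oc3cc(OC)c(OC)c(OC)c3Oc3cc(O)c(OC)c(O)c3)c(O)c2)c(O)c1 | intermediate
19 | CNP0273977.0: 2-{2-[4-(2-(3,4,5-trihydroxyphenoxy)-3,4,5-trihydroxyphenoxy)-3,5-dihydroxyphenoxy]-3,4,5-trihydroxyphenoxy}benzene-1,3,5-triol | Oc1cc(O)c(Oc2cc(O)c(O)c(O)c2Oc2cc(O)c(Oc3cc(O)c(O)c(O)c3Oc3cc(O)c(O)c(O)c3)c(O)c2)c(O)c1 | target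

Total step count: 13 steps (15 operations if each formate cleavage is counted apart from its Baeyer–Villiger oxidation).
Longest linear sequence: 8 steps (steps 1, 3, 4, 8, 9, 11, 12, 13 from 1; equally steps 5, 6, 7, 8, 9, 11, 12, 13 from 8).

Steps most likely to fail

Step 12. Methoxide may add at C4 of the two aryloxy-pyranones and expel the ring B or ring D phenoxide, which cuts the chain, or opened units may stall at the acyclic keto ester stage without closing. The fallback gives up the ring synthesis and joins five preformed benzene rings by known metal-catalysed diaryl ether couplings; it sets out from 2 and comes back at 19.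
- Ring B: 2 is converted with Tf2O and pyridine into 2-formyl-3,4,5-trimethoxyphenyl trifluoromethanesulfonate F1. Palladium-catalysed C–O coupling (Pd(OAc)2, t-BuXPhos, K3PO4, toluene, 100 °C) of F1 with commercial 2,4,6-trimethoxyphenol should give 2,3,4-trimethoxy-6-(2,4,6-trimethoxyphenoxy)benzaldehyde F2. Baeyer–Villiger oxidation with mCPBA gives 2,3,4-trimethoxy-6-(2,4,6-trimethoxyphenoxy)phenyl formate F3, and acidic methanolysis gives 2,3,4-trimethoxy-6-(2,4,6-trimethoxyphenoxy)phenol F4.
- Ring C: Ullmann coupling (CuI, picolinic acid, K3PO4, DMSO, 90 °C) of F4 with commercial 4-bromo-2,6-dimethoxybenzaldehyde gives 2,6-dimethoxy-4-[2,3,4-trimethoxy-6-(2,4,6-trimethoxyphenoxy)phenoxy]benzaldehyde F5. The same oxidation gives 2,6-dimethoxy-4-[2,3,4-trimethoxy-6-(2,4,6-trimethoxyphenoxy)phenoxy]phenyl formate F6 and then 2,6-dimethoxy-4-[2,3,4-trimethoxy-6-(2,4,6-trimethoxyphenoxy)phenoxy]phenol F7.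
- Ring D: palladium-catalysed coupling of F7 with a second portion of F1 gives 2,3,4-trimethoxy-6-{2,6-dimethoxy-4-[2,3,4-trimethoxy-6-(2,4,6-trimethoxyphenoxy)phenoxy]phenoxy}benzaldehyde F8, which is oxidised to 2,3,4-trimethoxy-6-{2,6-dimethoxy-4-[2,3,4-trimethoxy-6-(2,4,6-trimethoxyphenoxy)phenoxy]phenoxy}phenyl formate F9 and methanolysed to 2,3,4-trimethoxy-6-{2,6-dimethoxy-4-[2,3,4-trimethoxy-6-(2,4,6-trimethoxyphenoxy)phenoxy]phenoxy}phenol F10.
- Ring E and release: Ullmann coupling of F10 with commercial 5-bromo-1,2,3-trimethoxybenzene gives the tetradeca-O-methyl ether of the target F11, and BBr3 in CH2Cl2 cleaves all fourteen methyl ethers to 19.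

Step 7. Site selectivity may be lost: the phenoxide of 2 may also add at the vinylic C4–Br, or a second phenoxide may substitute the product. The fallback replaces the phenoxide displacement by a redox condensation in which only the alcohol carbon is activated; it sets out from 10 and comes back at 11. Silver-assisted hydrolysis of 10 (AgOSO2CF3, 2,6-di-tert-butylpyridine, acetone–water, rt) gives 4-bromo-6-(hydroxymethyl)-2H-pyran-2-one F12. Mitsunobu etherification of F12 with 2 (PPh3, DIAD, THF, 0 °C, betaine preformed) then gives 11 without any free phenoxide that could attack C4.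

Step 13. Cleavage of the methyl ethers flanked by two oxygen substituents may stay incomplete, and the pyrogallol-type rings B, D and E may oxidise in air during aqueous work-up and chromatography of the free polyphenol. The fallback changes the end-game from direct isolation to cleave, trap, purify and release; it sets out from 18 and comes back at 19. After the BBr3 treatment and removal of volatiles the crude phenol is acetylated in the same flask (Ac2O, pyridine, DMAP cat.) to the tetradeca-O-acetate of the target F13. This neutral, air-stable compound can be chromatographed, and partly methylated acetates can be separated and resubmitted. Acid-catalysed transesterification (HCl cat., degassed MeOH, Ar) then releases 19 beside volatile by-products only.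

Further compounds
F1 | step 12 | 2-formyl-3,4,5-trimethoxyphenyl trifluoromethanesulfonate | O=Cc1c(OS(=O)(=O)C(F)(F)F)cc(OC)c(OC)c1OC
F2 | step 12 | 2,3,4-trimethoxy-6-(2,4,6-trimethoxyphenoxy)benzaldehyde | COc1cc(OC)c(Oc2cc(OC)c(OC)c(OC)c2C=O)c(OC)c1
F3 | step 12 | 2,3,4-trimethoxy-6-(2,4,6-trimethoxyphenoxy)phenyl formate | COc1cc(OC)c(Oc2cc(OC)c(OC)c(OC)c2OC=O)c(OC)c1
F4 | step 12 | 2,3,4-trimethoxy-6-(2,4,6-trimethoxyphenoxy)phenol | COc1cc(OC)c(Oc2cc(OC)c(OC)c(OC)c2O)c(OC)c1
F5 | step 12 | 2,6-dimethoxy-4-[2,3,4-trimethoxy-6-(2,4,6-trimethoxyphenoxy)phenoxy]benzaldehyde | COc1cc(OC)c(Oc2cc(OC)c(OC)c(OC)c2Oc2cc(OC)c(C=O)c(OC)c2)c(OC)c1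
F6 | step 12 | 2,6-dimethoxy-4-[2,3,4-trimethoxy-6-(2,4,6-trimethoxyphenoxy)phenoxy]phenyl formate | COc1cc(OC)c(Oc2cc(OC)c(OC)c(OC)c2Oc2cc(OC)c(OC=O)c(OC)c2)c(OC)c1
F7 | step 12 | 2,6-dimethoxy-4-[2,3,4-trimethoxy-6-(2,4,6-trimethoxyphenoxy)phenoxy]phenol | COc1cc(OC)c(Oc2cc(OC)c(OC)c(OC)c2Oc2cc(OC)c(O)c(OC)c2)c(OC)c1
F8 | step 12 | 2,3,4-trimethoxy-6-{2,6-dimethoxy-4-[2,3,4-trimethoxy-6-(2,4,6-trimethoxyphenoxy)phenoxy]phenoxy}benzaldehyde | COc1cc(OC)c(Oc2cc(OC)c(OC)c(OC)c2Oc2cc(OC)c(Oc3cc(OC)c(OC)c(OC)c3C=O)c(OC)c2)c(OC)c1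
F9 | step 12 | 2,3,4-trimethoxy-6-{2,6-dimethoxy-4-[2,3,4-trimethoxy-6-(2,4,6-trimethoxyphenoxy)phenoxy]phenoxy}phenyl formate | COc1cc(OC)c(Oc2cc(OC)c(OC)c(OC)c2Oc2cc(OC)c(Oc3cc(OC)c(OC)c(OC)c3OC=O)c(OC)c2)c(OC)c1
F10 | step 12 | 2,3,4-trimethoxy-6-{2,6-dimethoxy-4-[2,3,4-trimethoxy-6-(2,4,6-trimethoxyphenoxy)phenoxy]phenoxy}phenol | COc1cc(OC)c(Oc2cc(OC)c(OC)c(OC)c2Oc2cc(OC)c(Oc3cc(OC)c(OC)c(OC)c3O)c(OC)c2)c(OC)c1
F11 | step 12 | tetradeca-O-methyl ether of the target | COc1cc(OC)c(Oc2cc(OC)c(OC)c(OC)c2Oc2cc(OC)c(Oc3cc(OC)c(OC)c(OC)c3Oc3cc(OC)c(OC)c(OC)c3)c(OC)c2)c(OC)c1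
F12 | step 7 | 4-bromo-6-(hydroxymethyl)-2H-pyran-2-one | OCC1=CC(Br)=CC(=O)O1
F13 | step 13 | tetradeca-O-acetate of the target | CC(=O)Oc1cc(OC(C)=O)c(Oc2cc(OC(C)=O)c(OC(C)=O)c(OC(C)=O)c2Oc2cc(OC(C)=O)c(Oc3cc(OC(C)=O)c(OC(C)=O)c(OC(C)=O)c3Oc3cc(OC(C)=O)c(OC(C)=O)c(OC(C)=O)c3)c(OC(C)=O)c2)c(OC(C)=O)c1
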